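**Retrosynthetic overview**
- The target comes from borohydride reduction of the ring B formyl group of the corresponding aldehyde acid (the CH2OH is carried as CHO until the last step).
- Key disconnection: the diaryl ether C–O bond (ring A C-6 to ring B O-2). It is made by a site-selective copper-catalysed coupling of a ring A 6-bromobenzoic acid with the unprotected ring B catechol aldehyde.
- The ring A bromo acid comes from CO2 and lithiation between OMe and Br of the (R)-carbinol, itself made by enantioselective isobutyl addition to 4-bromo-2-methoxybenzaldehyde (sets the only stereocentre).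
- The ring B catechol aldehyde comes from O-demethylation of 2-hydroxy-3-methoxy-5-methylbenzaldehyde.
- No ring is formed: rings A and B are both bought as benzenes and joined in the penultimate step.

Assumption: 4-bromo-2-methoxybenzaldehyde, isobutylmagnesium bromide solution and 2-hydroxy-3-methoxy-5-methylbenzaldehyde are taken as inexpensive catalogue chemicals; the stereocentre in the SMILES is read as (R).

**Step 1**
Reactants: 1 4-bromo-2-methoxybenzaldehyde; 2 isobutylmagnesium bromide
Product: 4 (1R)-1-(4-bromo-2-methoxyphenyl)-3-methylbutan-1-ol, via isobutyltitanium triisopropoxide 3 (not isolated)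
Conditions: 2 (2.2 equiv) premixed with Ti(OiPr)4 at −78 °C, added over 2 h to 1, Ti(OiPr)4 (5.8 equiv in total), (R)-3-(3,5-diphenylphenyl)-H8-BINOL (2 mol %), CH2Cl2/Et2O, 0 °C; 1 M HCl
Reagents that add atoms: isobutylmagnesium bromide (compound 2), CC(C)C[Mg]Br
Why: Catalytic enantioselective Grignard (alkyltitanium) addition to an aryl aldehyde; the chiral titanium BINOLate delivers the isobutyl group of 3 to the Re face, which gives the (R)-carbinol (ligand sense chosen by analogy with benzaldehyde, to be confirmed by Mosher ester analysis), and the aryl bromide is inert at 0 °C.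

**Step 2**
Reactants: 4 (1R)-1-(4-bromo-2-methoxyphenyl)-3-methylbutan-1-ol
Product: 6 6-bromo-3-[(1R)-1-hydroxy-3-methylbutyl]-2-methoxybenzoic acid, via dilithiated alcohol 5 (not isolated)
Conditions: LDA (commercial, 2.3 equiv), THF, −78 °C, 1 h; CO2 (g), −78 °C to rt; 1 M HCl to pH 3
Reagents that add atoms: carbon dioxide, O=C=O
Why: Directed ortho-metalation followed by carboxylation; LDA removes the most acidic ring proton (flanked by OMe and Br), −78 °C keeps the ortho-bromoaryllithium from losing LiBr, and the carbinol centre is protected as its lithium alkoxide.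

**Step 3**
Reactants: 7 2-hydroxy-3-methoxy-5-methylbenzaldehyde
Product: 8 2,3-dihydroxy-5-methylbenzaldehyde
Conditions: BBr3 (2.5 equiv), CH2Cl2, −78 to 0 °C; H2O
Reagents that add atoms: none
Why: Lewis-acid O-demethylation of an aryl methyl ether with BBr3; the aldehyde and the ring methyl group are untouched.

**Step 4**
Reactants: 6 6-bromo-3-[(1R)-1-hydroxy-3-methylbutyl]-2-methoxybenzoic acid; 8 2,3-dihydroxy-5-methylbenzaldehyde (1.3 equiv)
Product: 9 6-(2-formyl-6-hydroxy-4-methylphenoxy)-3-[(1R)-1-hydroxy-3-methylbutyl]-2-methoxybenzoic acid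
Conditions: Cu2O (5 mol %), K2CO3 (2.0 equiv), pyridine (1 equiv), DMF, 90 °C, argon; 1 M HCl to pH 3 at 0 °C
Reagents that add atoms: none
Why: Proposed new method: a protecting-group-free, site-selective Hurtley-type (Ullmann) C–O coupling of an unprotected 3-hydroxysalicylaldehyde. With one base equivalent per acidic proton only the formyl-conjugated 2-OH of 8 is ionised (pKa about 8), while the 3-OH stays protonated and hydrogen-bonded. Monovalent copper is held between the ortho-carboxylate of 6, which directs oxidative addition of C–Br to an aryl trivalent copper chelate, and the O-2/CHO salicylaldehydate chelate of 8, so reductive elimination forms the aryl–O-2 bond. The carboxylate-deactivated ring A cannot scramble to O-3 by Smiles rearrangement. Closest known reactions: the Hurtley/Ullmann–Goldberg condensation of 2-halobenzoic acids with simple phenols, and monoanion-selective O-alkylation of dihydroxybenzaldehydes. No stereocentre is formed and the (R)-carbinol is a spectator.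

**Step 5**
Reactants: 9 6-(2-formyl-6-hydroxy-4-methylphenoxy)-3-[(1R)-1-hydroxy-3-methylbutyl]-2-methoxybenzoic acid
Product: 10 6-[2-hydroxy-6-(hydroxymethyl)-4-methylphenoxy]-3-[(1R)-1-hydroxy-3-methylbutyl]-2-methoxybenzoic acid
Conditions: NaBH4 (1.5 equiv), THF/MeOH, 0 °C; 1 M HCl to pH 3 at 0 °C
Reagents that add atoms: none
Why: Chemoselective borohydride reduction of the aryl aldehyde; carboxylate, diaryl ether and the benzylic stereocentre are untouched, and cold mild acidification avoids ionising the benzylic alcohols.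

**Compound list**
1 | 4-bromo-2-methoxybenzaldehyde | COc1cc(Br)ccc1C=O | starting material
2 | isobutylmagnesium bromide | CC(C)C[Mg]Br | starting material
3 | isobutyltitanium triisopropoxide | CC(C)C[Ti](OC(C)C)(OC(C)C)OC(C)C | intermediate
4 | (1R)-1-(4-bromo-2-methoxyphenyl)-3-methylbutan-1-ol | COc1cc(Br)ccc1[C@H](O)CC(C)C | intermediate
5 | lithium (1R)-1-(4-bromo-3-lithio-2-methoxyphenyl)-3-methylbutan-1-olate | COc1c([Li])c(Br)ccc1[C@H](O[Li])CC(C)C | intermediate
6 | 6-bromo-3-[(1R)-1-hydroxy-3-methylbutyl]-2-methoxybenzoic acid | COc1c([C@H](O)CC(C)C)ccc(Br)c1C(=O)O | intermediate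
7 | 2-hydroxy-3-methoxy-5-methylbenzaldehyde | COc1cc(C)cc(C=O)c1O | starting material
8 | 2,3-dihydroxy-5-methylbenzaldehyde | Cc1cc(O)c(O)c(C=O)c1 | intermediate
9 | 6-(2-formyl-6-hydroxy-4-methylphenoxy)-3-[(1R)-1-hydroxy-3-methylbutyl]-2-methoxybenzoic acid | COc1c([C@H](O)CC(C)C)ccc(Oc2c(O)cc(C)cc2C=O)c1C(=O)O | intermediate
10 | 6-[2-hydroxy-6-(hydroxymethyl)-4-methylphenoxy]-3-[(1R)-1-hydroxy-3-methylbutyl]-2-methoxybenzoic acid | COc1c([C@H](O)CC(C)C)ccc(Oc2c(O)cc(C)cc2CO)c1C(=O)O | target

**Totals**
Total step count: 5. Longest linear sequence: 4 steps (steps 1, 2, 4, 5); the ring B branch is 3 steps (steps 3, 4, 5).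

**Steps most likely to fail, with fallbacks**

Step 4 (the proposed new site-selective coupling). The risks are arylation at O-3, oxidation of the free catechol, and a sluggish reaction of the hindered phenoxide. The fallback uses known chemistry, sets out from 8 (with 6) and rejoins the route at 10. The dianion of 8 (NaH 2.1 equiv, DMSO) is alkylated with benzyl bromide (1.0 equiv) at the more nucleophilic O-3 to give 3-(benzyloxy)-2-hydroxy-5-methylbenzaldehyde F1. A conventional Hurtley coupling of F1, which has only one free phenol, with 6 (Cu2O, K2CO3, pyridine, DMF, 100 °C) gives 6-[2-(benzyloxy)-6-formyl-4-methylphenoxy]-3-[(1R)-1-hydroxy-3-methylbutyl]-2-methoxybenzoic acid F2. NaBH4 reduction gives 6-[2-(benzyloxy)-6-(hydroxymethyl)-4-methylphenoxy]-3-[(1R)-1-hydroxy-3-methylbutyl]-2-methoxybenzoic acid F3. Hydrogenolysis (H2 1 atm, Pd/C, EtOAc, rt, stopped at full conversion) gives 10; the aryl benzyl ether cleaves much faster than the two benzylic alcohols.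

Step 1 (enantioselectivity with an ortho-methoxy aldehyde and a branched Grignard reagent). The fallback sets out from 1 and 2 and rejoins at 4, setting the centre by reduction instead of alkylation. Uncatalysed addition of 2 to 1 (THF, 0 °C) gives racemic 1-(4-bromo-2-methoxyphenyl)-3-methylbutan-1-ol F4. MnO2 in CH2Cl2 gives 1-(4-bromo-2-methoxyphenyl)-3-methylbutan-1-one F5. Noyori asymmetric transfer hydrogenation (RuCl[(R,R)-TsDPEN](p-cymene) 1 mol %, HCO2H/Et3N, 30 °C) gives (R)-configured 4.

Step 2 (benzyne formation or halogen migration of the ortho-bromoaryllithium before CO2 capture). The fallback sets out from 4 and rejoins at 6, never accumulating the aryllithium. Deprotonation with LiTMP in the presence of B(OiPr)3 (in situ quench, THF, −78 °C), then pinacol, gives (1R)-1-[4-bromo-2-methoxy-3-(4,4,5,5-tetramethyl-1,3,2-dioxaborolan-2-yl)phenyl]-3-methylbutan-1-ol F6. Copper-catalysed carboxylation of the arylboronic ester (CuCl(IPr) 5 mol %, KOtBu, CO2 1 atm, THF, 70 °C; acid work-up) gives 6.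

**Further compounds**
F1 | step 4 | 3-(benzyloxy)-2-hydroxy-5-methylbenzaldehyde | Cc1cc(OCc2ccccc2)c(O)c(C=O)c1
F2 | step 4 | 6-[2-(benzyloxy)-6-formyl-4-methylphenoxy]-3-[(1R)-1-hydroxy-3-methylbutyl]-2-methoxybenzoic acid | COc1c([C@H](O)CC(C)C)ccc(Oc2c(OCc3ccccc3)cc(C)cc2C=O)c1C(=O)O
F3 | step 4 | 6-[2-(benzyloxy)-6-(hydroxymethyl)-4-methylphenoxy]-3-[(1R)-1-hydroxy-3-methylbutyl]-2-methoxybenzoic acid | COc1c([C@H](O)CC(C)C)ccc(Oc2c(OCc3ccccc3)cc(C)cc2CO)c1C(=O)O
F4 | step 1 | rac-1-(4-bromo-2-methoxyphenyl)-3-methylbutan-1-ol | COc1cc(Br)ccc1C(O)CC(C)C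
F5 | step 1 | 1-(4-bromo-2-methoxyphenyl)-3-methylbutan-1-one | COc1cc(Br)ccc1C(=O)CC(C)C
F6 | step 2 | (1R)-1-[4-bromo-2-methoxy-3-(4,4,5,5-tetramethyl-1,3,2-dioxaborolan-2-yl)phenyl]-3-methylbutan-1-ol | COc1c(B2OC(C)(C)C(C)(C)O2)c(Br)ccc1[C@H](O)CC(C)C
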